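The seven-membered ring is opened at the two bonds that leave the ring-fusion atoms, C9a–C9 and C4a–C5 (benzo[7]annulene numbering). Because C4a is allylic to the C3=C4 bond of the six-membered ring, that ring is the trace of a cyclohexa-1,3-diene that has taken up the five-carbon chain C5–C9 syn across one double bond. One palladium cascade does this: the vinyl iodide end of the chain adds to the diene, and the allylpalladium so formed inserts the isopropenyl end, then takes up hydride. The chain, a dioxolane iodo-diene, comes from D-tartaric acid (C6, C7); the partner is an (R)-2-methylcyclohexa-2,4-dienyl silyl ether.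

Key step: step 10

Remark: the bicyclic compounds are named as benzo[7]annulenes (C1–C4 six-membered ring, C4a and C9a ring fusion, C5–C9 seven-membered ring), and the 6,7-acetonide is named as an isopropylidenedioxy group. The final esterification consumes two equivalents of angelic acid, one for each hydroxyl group.

Step 1
Reactants: 1 dimethyl (4S,5S)-2,2-dimethyl-1,3-dioxolane-4,5-dicarboxylate (acetonide of dimethyl D-tartrate)
Product: 2 (4S,5S)-5-(methoxycarbonyl)-2,2-dimethyl-1,3-dioxolane-4-carboxylic acid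
Conditions: KOH (1.0 equiv), MeOH, rt; then aq. HCl
Reagents that add atoms: potassium hydroxide, [K+].[OH-]
Why: Monosaponification of a C2-symmetric diester, in which the first carboxylate formed slows hydrolysis of the second ester, so one equivalent of hydroxide should stop at the half-ester with both stereocentres untouched.

Step 2
Reactants: 2 (4S,5S)-5-(methoxycarbonyl)-2,2-dimethyl-1,3-dioxolane-4-carboxylic acid
Product: 4 methyl (4S,5S)-5-acetyl-2,2-dimethyl-1,3-dioxolane-4-carboxylate, via acid chloride 3 (not isolated)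
Conditions: (COCl)2, cat. DMF, CH2Cl2, 0 °C to rt; then Me2CuLi, Et2O, −78 °C
Reagents that add atoms: lithium dimethylcuprate, [Li+].C[Cu-]C; oxalyl chloride, O=C(Cl)C(Cl)=O (chlorine of 3 only)
Why: Acid chloride formation followed by Gilman cuprate acylation should give the methyl ketone without over-addition and without touching the methyl ester or the α-alkoxy stereocentres.

Step 3
Reactants: 4 methyl (4S,5S)-5-acetyl-2,2-dimethyl-1,3-dioxolane-4-carboxylate
Product: 5 methyl (4S,5R)-2,2-dimethyl-5-(prop-1-en-2-yl)-1,3-dioxolane-4-carboxylate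
Conditions: Ph3PCH3Br, KOt-Bu, THF, 0 °C to rt
Reagents that add atoms: methyltriphenylphosphonium bromide, C[P+](c1ccccc1)(c1ccccc1)c1ccccc1.[Br-]
Why: Wittig methylenation is chemoselective for the ketone over the ester, and any enolisation next to the ketone can only return the more stable trans-dioxolane.

Step 4
Reactants: 5 methyl (4S,5R)-2,2-dimethyl-5-(prop-1-en-2-yl)-1,3-dioxolane-4-carboxylate
Product: 6 (4S,5R)-2,2-dimethyl-5-(prop-1-en-2-yl)-1,3-dioxolane-4-carbaldehyde
Conditions: i-Bu2AlH (1.05 equiv), CH2Cl2, −78 °C; aq. potassium sodium tartrate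
Reagents that add atoms: none
Why: Half-reduction of an α-alkoxy ester with i-Bu2AlH should stop at the chelated aluminium hemiacetal at −78 °C and release the aldehyde on work-up.

Step 5
Reactants: 6 (4S,5R)-2,2-dimethyl-5-(prop-1-en-2-yl)-1,3-dioxolane-4-carbaldehyde
Product: 7 (4R,5R)-4-[(1Z)-2-iodoprop-1-en-1-yl]-2,2-dimethyl-5-(prop-1-en-2-yl)-1,3-dioxolane
Conditions: Ph3PEtI, n-BuLi, THF; I2, −78 °C; NaN(SiMe3)2; then 6, −78 to −20 °C
Reagents that add atoms: ethyltriphenylphosphonium iodide, CC[P+](c1ccccc1)(c1ccccc1)c1ccccc1.[I-]; iodine, II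
Why: Stork–Zhao-type Wittig olefination with the α-iodo ylide should give the trisubstituted (Z)-vinyl iodide (iodine cis to the dioxolane), the geometry that later becomes the cis ring alkene.

Step 6
Reactants: 8 2-methylcyclohex-2-en-1-one
Product: 9 4-bromo-2-methylcyclohex-2-en-1-one (racemic)
Conditions: NBS, AIBN (cat.), PhCF3, 80 °C
Reagents that add atoms: N-bromosuccinimide, O=C1CCC(=O)N1Br
Why: Wohl–Ziegler allylic bromination should take place at the ring γ-CH2 through the allyl radical conjugated with the enone, and the bromine-bearing centre is erased in step 9.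

Step 7
Reactants: 9 4-bromo-2-methylcyclohex-2-en-1-one
Product: 10 (1R)-4-bromo-2-methylcyclohex-2-en-1-ol (both C4 epimers)
Conditions: (S)-2-methyl-CBS-oxazaborolidine (10 mol %), BH3·SMe2, THF, −20 °C; then MeOH
Reagents that add atoms: none
Why: Corey–Bakshi–Shibata 1,2-reduction should set the carbinol centre as (1R) under catalyst control, the alkenyl branch acting as the large group as in aryl alkyl ketones.

Step 8
Reactants: 10 (1R)-4-bromo-2-methylcyclohex-2-en-1-ol
Product: 11 {[(1R)-4-bromo-2-methylcyclohex-2-en-1-yl]oxy}(tert-butyl)dimethylsilane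
Conditions: TBSOTf, 2,6-lutidine, CH2Cl2, −78 °C
Reagents that add atoms: tert-butyldimethylsilyl trifluoromethanesulfonate, CC(C)(C)[Si](C)(C)OS(=O)(=O)C(F)(F)F
Why: Silylation with the silyl triflate and a hindered, non-nucleophilic pyridine base at low temperature should protect the secondary allylic alcohol without displacing the allylic bromide, and the resulting ether does not ionise under the later palladium conditions.

Step 9
Reactants: 11 {[(1R)-4-bromo-2-methylcyclohex-2-en-1-yl]oxy}(tert-butyl)dimethylsilane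
Product: 12 tert-butyldimethyl{[(1R)-2-methylcyclohexa-2,4-dien-1-yl]oxy}silane
Conditions: DBU, toluene, 80 °C
Reagents that add atoms: none
Why: E2 dehydrobromination can only remove a C5 hydrogen, so both bromide epimers should converge on the conjugated 2,4-diene with the silyloxy stereocentre intact.

Step 10
Reactants: 7 (4R,5R)-4-[(1Z)-2-iodoprop-1-en-1-yl]-2,2-dimethyl-5-(prop-1-en-2-yl)-1,3-dioxolane; 12 tert-butyldimethyl{[(1R)-2-methylcyclohexa-2,4-dien-1-yl]oxy}silane
Product: 13 tert-butyl{[(2R,4aS,6R,7R,9aR)-6,7-(isopropylidenedioxy)-3,5,5,9-tetramethyl-2,4a,5,6,7,9a-hexahydro-1H-benzo[7]annulen-2-yl]oxy}dimethylsilane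
Conditions: Pd(OAc)2 (10 mol %), PPh3 (20 mol %), Bu4NCl, 12 (1.5 equiv), Et3N, DMF, 70 °C, HCO2H added slowly
Reagents that add atoms: none
Why: Proposed new method: oxidative addition of zerovalent palladium to the C–I bond of 7 gives an alkenylpalladium iodide that should add syn across the unsubstituted terminal double bond of diene 12 on the face opposite the silyloxy group (new C9–C9a bond); the resulting allylpalladium, held on that same face, should insert the tethered isopropenyl group at its internal carbon (new C4a–C5 bond, quaternary C5), and the neopentylpalladium, which has no β-hydrogen, is reduced by formate to the second methyl group. The closest known reactions are the Heck carbopalladation of 1,3-dienes to allylpalladium species that are captured in a second bond-forming event, and the intramolecular insertion of an alkene into an allylpalladium (palladium-ene cyclisation) ended by hydride capture; their union in a seven-membered closure on this substrate class is new. The seven-membered ring closes in the 7-exo-trig mode. C9a is set by the C2 silyloxy stereocentre (anti addition), C4a by suprafacial delivery from palladium on the same face (hence the cis ring fusion), and C6 and C7 come unchanged from D-tartrate. The step needs the alkenylpalladium to take the diene before it attacks its own isopropenyl group, which the trans-dioxolane should secure because a 5-exo closure would build a trans-fused bicyclo[3.3.0]octene and a 6-endo closure needs a twisted insertion geometry that capture by the excess diene should outrun. It also needs insertion to outrun hydride capture of the allylpalladium, which the slow addition of formic acid should favour.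

Step 11
Reactants: 13 tert-butyl{[(2R,4aS,6R,7R,9aR)-6,7-(isopropylidenedioxy)-3,5,5,9-tetramethyl-2,4a,5,6,7,9a-hexahydro-1H-benzo[7]annulen-2-yl]oxy}dimethylsilane
Product: 14 (2R,4aS,6R,7R,9aR)-6,7-(isopropylidenedioxy)-3,5,5,9-tetramethyl-2,4a,5,6,7,9a-hexahydro-1H-benzo[7]annulen-2-ol
Conditions: TBAF, THF, rt
Reagents that add atoms: none
Why: Fluoride cleavage of the secondary allylic silyl ether leaves the acetonide and both alkenes untouched.

Step 12
Reactants: 14 (2R,4aS,6R,7R,9aR)-6,7-(isopropylidenedioxy)-3,5,5,9-tetramethyl-2,4a,5,6,7,9a-hexahydro-1H-benzo[7]annulen-2-ol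
Product: 15 (4aS,6R,7R,9aR)-6,7-(isopropylidenedioxy)-3,5,5,9-tetramethyl-1,4a,5,6,7,9a-hexahydro-2H-benzo[7]annulen-2-one
Conditions: MnO2 (excess), CH2Cl2, rt
Reagents that add atoms: none
Why: MnO2 oxidises only the allylic alcohol, which removes the auxiliary C2 stereocentre and gives the conjugated 2-methylcyclohexenone of the target.

Step 13
Reactants: 15 (4aS,6R,7R,9aR)-6,7-(isopropylidenedioxy)-3,5,5,9-tetramethyl-1,4a,5,6,7,9a-hexahydro-2H-benzo[7]annulen-2-one
Product: 16 (4aS,6R,7R,9aR)-6,7-dihydroxy-3,5,5,9-tetramethyl-1,4a,5,6,7,9a-hexahydro-2H-benzo[7]annulen-2-one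
Conditions: AcOH/H2O 4:1, 50 °C
Reagents that add atoms: none
Why: Acid-catalysed hydrolysis of the strained trans-fused acetonide should free the trans-diol under conditions mild enough for the enone and the allylic C7 carbinol.

Step 14
Reactants: 16 (4aS,6R,7R,9aR)-6,7-dihydroxy-3,5,5,9-tetramethyl-1,4a,5,6,7,9a-hexahydro-2H-benzo[7]annulen-2-one; 17 angelic acid (first equivalent)
Product: 19 (4aS,6R,7R,9aR)-3,5,5,9-tetramethyl-2-oxo-2,4a,5,6,7,9a-hexahydro-1H-benzo[7]annulene-6,7-diyl bis[(2Z)-2-methylbut-2-enoate], via mixed anhydride 18 (not isolated)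
Conditions: 17 (2.5 equiv in all), 2,4,6-trichlorobenzoyl chloride (2.5 equiv), Et3N, toluene, rt; then 16, 75 °C
Reagents that add atoms: angelic acid (second equivalent of 17, for the second ester), C/C=C(/C)C(=O)O; 2,4,6-trichlorobenzoyl chloride, O=C(Cl)c1c(Cl)cc(Cl)cc1Cl (aroyl group of 18 only)
Why: Yamaguchi-type mixed-anhydride esterification without DMAP, with one equivalent of anhydride 18 consumed at each secondary hydroxyl, should give the bis-ester while keeping the (Z)-geometry of both angeloyl groups.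

Compound list
1 | dimethyl (4S,5S)-2,2-dimethyl-1,3-dioxolane-4,5-dicarboxylate | CC1(C)O[C@H](C(=O)OC)[C@@H](C(=O)OC)O1 | starting material
2 | (4S,5S)-5-(methoxycarbonyl)-2,2-dimethyl-1,3-dioxolane-4-carboxylic acid | CC1(C)O[C@H](C(=O)OC)[C@@H](C(=O)O)O1 | intermediate
3 | methyl (4S,5S)-5-(chlorocarbonyl)-2,2-dimethyl-1,3-dioxolane-4-carboxylate | CC1(C)O[C@H](C(=O)OC)[C@@H](C(=O)Cl)O1 | intermediate
4 | methyl (4S,5S)-5-acetyl-2,2-dimethyl-1,3-dioxolane-4-carboxylate | CC1(C)O[C@H](C(=O)OC)[C@@H](C(C)=O)O1 | intermediate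
5 | methyl (4S,5R)-2,2-dimethyl-5-(prop-1-en-2-yl)-1,3-dioxolane-4-carboxylate | CC1(C)O[C@H](C(=O)OC)[C@@H](C(C)=C)O1 | intermediate
6 | (4S,5R)-2,2-dimethyl-5-(prop-1-en-2-yl)-1,3-dioxolane-4-carbaldehyde | CC1(C)O[C@H](C=O)[C@@H](C(C)=C)O1 | intermediate
7 | (4R,5R)-4-[(1Z)-2-iodoprop-1-en-1-yl]-2,2-dimethyl-5-(prop-1-en-2-yl)-1,3-dioxolane | CC1(C)O[C@H](/C=C(/C)I)[C@@H](C(C)=C)O1 | intermediate
8 | 2-methylcyclohex-2-en-1-one | CC1=CCCCC1=O | starting material
9 | 4-bromo-2-methylcyclohex-2-en-1-one (racemic) | CC1=CC(Br)CCC1=O | intermediate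
10 | (1R)-4-bromo-2-methylcyclohex-2-en-1-ol (both C4 epimers) | CC1=CC(Br)CC[C@H]1O | intermediate
11 | {[(1R)-4-bromo-2-methylcyclohex-2-en-1-yl]oxy}(tert-butyl)dimethylsilane | CC1=CC(Br)CC[C@H]1O[Si](C)(C)C(C)(C)C | intermediate
12 | tert-butyldimethyl{[(1R)-2-methylcyclohexa-2,4-dien-1-yl]oxy}silane | CC1=CC=CC[C@H]1O[Si](C)(C)C(C)(C)C | intermediate
13 | tert-butyl{[(2R,4aS,6R,7R,9aR)-6,7-(isopropylidenedioxy)-3,5,5,9-tetramethyl-2,4a,5,6,7,9a-hexahydro-1H-benzo[7]annulen-2-yl]oxy}dimethylsilane | CC1(C)O[C@@H]2C=C(C)[C@@H]3C[C@@H](O[Si](C)(C)C(C)(C)C)C(C)=C[C@@H]3C(C)(C)[C@H]2O1 | intermediate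
14 | (2R,4aS,6R,7R,9aR)-6,7-(isopropylidenedioxy)-3,5,5,9-tetramethyl-2,4a,5,6,7,9a-hexahydro-1H-benzo[7]annulen-2-ol | CC1(C)O[C@@H]2C=C(C)[C@@H]3C[C@@H](O)C(C)=C[C@@H]3C(C)(C)[C@H]2O1 | intermediate
15 | (4aS,6R,7R,9aR)-6,7-(isopropylidenedioxy)-3,5,5,9-tetramethyl-1,4a,5,6,7,9a-hexahydro-2H-benzo[7]annulen-2-one | CC1(C)O[C@@H]2C=C(C)[C@@H]3CC(=O)C(C)=C[C@@H]3C(C)(C)[C@H]2O1 | intermediate
16 | (4aS,6R,7R,9aR)-6,7-dihydroxy-3,5,5,9-tetramethyl-1,4a,5,6,7,9a-hexahydro-2H-benzo[7]annulen-2-one | O[C@@H]1C=C(C)[C@@H]2CC(=O)C(C)=C[C@@H]2C(C)(C)[C@H]1O | intermediate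
17 | angelic acid, (2Z)-2-methylbut-2-enoic acid | C/C=C(/C)C(=O)O | starting material
18 | (2Z)-2-methylbut-2-enoic 2,4,6-trichlorobenzoic anhydride | C/C=C(/C)C(=O)OC(=O)c1c(Cl)cc(Cl)cc1Cl | intermediate
19 | (4aS,6R,7R,9aR)-3,5,5,9-tetramethyl-2-oxo-2,4a,5,6,7,9a-hexahydro-1H-benzo[7]annulene-6,7-diyl bis[(2Z)-2-methylbut-2-enoate] | C/C=C(/C)C(=O)O[C@@H]1C=C(C)[C@@H]2CC(=O)C(C)=C[C@@H]2C(C)(C)[C@H]1OC(=O)/C(C)=C\C | target

Total step count: 14. Longest linear sequence: 10 steps (steps 1–5 and 10–14).

Steps most likely to fail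

Step 10 (Proposed new method). The allylpalladium intermediate may be captured by hydride, or lose a β-hydrogen, before it inserts the isopropenyl group, so that only the C9–C9a bond is formed. Fallback, setting out from 7 and 12 and coming back at 13: the cascade is run with no hydride source under the conditions of palladium-catalysed carboiodination (Pd(P(t-Bu)3)2 cat., toluene, 100 °C). There the allylpalladium iodide has no reductive exit, and the neopentylpalladium iodide closes the cycle by carbon–iodine reductive elimination to the primary iodide tert-butyl{[(2R,4aS,6R,7R,9aR)-5-(iodomethyl)-6,7-(isopropylidenedioxy)-3,5,9-trimethyl-2,4a,5,6,7,9a-hexahydro-1H-benzo[7]annulen-2-yl]oxy}dimethylsilane F1. Radical reduction of F1 (Bu3SnH at high concentration, AIBN, toluene, 80 °C) then gives 13.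

Step 6. Hydrogen abstraction at the C2 methyl group and over-bromination may compete with bromination at the ring γ-position. Fallback, setting out from 8 and coming back at 9: acid-catalysed enol acetylation (isopropenyl acetate, TsOH, reflux) gives the linear dienyl ester 2-methylcyclohexa-1,3-dien-1-yl acetate F2. Ionic γ-bromination of F2 with NBS in aqueous THF at 0 °C returns 9 without a radical chain.

Step 14. The angeloyl group may isomerise to tigloyl during activation, and acylation of the neopentyl C6 hydroxyl may stall. Fallback, setting out from 16 and coming back at 19: both hydroxyls are esterified with 2-[bis(2,2,2-trifluoroethoxy)phosphoryl]propanoic acid (DCC, DMAP, CH2Cl2) to give (4aS,6R,7R,9aR)-3,5,5,9-tetramethyl-2-oxo-2,4a,5,6,7,9a-hexahydro-1H-benzo[7]annulene-6,7-diyl bis{2-[bis(2,2,2-trifluoroethoxy)phosphoryl]propanoate} F3. A Still–Gennari olefination of F3 with acetaldehyde (KN(SiMe3)2, 18-crown-6, THF, −78 °C) builds the two (Z)-2-methylbut-2-enoates on the substrate.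

Further compounds
F1 | step 10 | tert-butyl{[(2R,4aS,6R,7R,9aR)-5-(iodomethyl)-6,7-(isopropylidenedioxy)-3,5,9-trimethyl-2,4a,5,6,7,9a-hexahydro-1H-benzo[7]annulen-2-yl]oxy}dimethylsilane | CC1(C)O[C@@H]2C=C(C)[C@@H]3C[C@@H](O[Si](C)(C)C(C)(C)C)C(C)=C[C@@H]3C(C)(CI)[C@H]2O1
F2 | step 6 | 2-methylcyclohexa-1,3-dien-1-yl acetate | CC(=O)OC1=C(C)C=CCC1
F3 | step 14 | (4aS,6R,7R,9aR)-3,5,5,9-tetramethyl-2-oxo-2,4a,5,6,7,9a-hexahydro-1H-benzo[7]annulene-6,7-diyl bis{2-[bis(2,2,2-trifluoroethoxy)phosphoryl]propanoate} | CC(C(=O)O[C@@H]1C=C(C)[C@@H]2CC(=O)C(C)=C[C@@H]2C(C)(C)[C@H]1OC(=O)C(C)P(=O)(OCC(F)(F)F)OCC(F)(F)F)P(=O)(OCC(F)(F)F)OCC(F)(F)F
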